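The quinone ring is numbered C1(=O), C2(OMe), C3(H), C4(=O), C5(CH3), C6(docosyl). Its C2=C3 bond bears only methoxy and hydrogen and is therefore cut by ring-closing metathesis: an acyclic 1,4-diketone whose carbonyls carry a 1-methoxyvinyl group (future C2) and a vinyl group (future C3) closes in one operation to the six-membered ene-dione, the keto tautomer of the hydroquinone. The precursor, 4-docosyl-2-methoxy-5-methylocta-1,7-diene-3,6-dione, rests on a lactone-derived C1–C6–C5–C4 backbone that places docosyl beside the methoxyvinyl ketone; each carbon nucleophile meets a substrate with a single reactive carbonyl, and enolisation followed by oxidation delivers the quinone.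

Key step: step 7

Remark: the target is achiral. Lactone 1 is used as the racemate, and every sp3 centre of the intermediates is carried as a mixture and later becomes sp2, so the SMILES carry no stereodescriptors.

Step 1
Reactants: 1 4-methyldihydrofuran-2(3H)-one (racemic); 2 1-bromodocosane
Product: 4 3-docosyl-4-methyldihydrofuran-2(3H)-one (racemic diastereomer mixture), via lactone lithium enolate 3 (not isolated)
Conditions: LiN(i-Pr)2 (LDA), THF, –78 °C; then 2, DMPU, –78 → –20 °C
Reagents that add atoms: none
Why: Enolate alkylation, in which the kinetic lithium enolate of the lactone displaces bromide from the primary halide in an SN2 reaction accelerated by DMPU; attack anti to the C4 methyl group should favour the trans lactone, although both centres are erased in step 8.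

Step 2
Reactants: 4 3-docosyl-4-methyldihydrofuran-2(3H)-one
Product: 5 2-docosyl-4-hydroxy-N-methoxy-N,3-dimethylbutanamide (diastereomer mixture)
Conditions: MeNHOMe·HCl, Me3Al, CH2Cl2, 0 °C → rt; aq. KNaC4H4O6 work-up; crude taken on at once
Reagents that add atoms: N,O-dimethylhydroxylamine hydrochloride, CNOC.Cl
Why: Weinreb aminolysis of a lactone, in which the aluminium amide made from Me3Al and the amine salt activates the lactone carbonyl and delivers the amine; the open-chain hydroxy amide is used crude before it can close back to the lactone, and no stereocentre is touched.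

Step 3
Reactants: 5 2-docosyl-4-hydroxy-N-methoxy-N,3-dimethylbutanamide
Product: 6 2-docosyl-N-methoxy-N,3-dimethyl-4-oxobutanamide (diastereomer mixture)
Conditions: Dess–Martin periodinane, NaHCO3, CH2Cl2, 0 °C → rt
Reagents that add atoms: none
Why: Dess–Martin oxidation of the primary alcohol to the aldehyde should be fast enough under buffered, non-aqueous conditions to outrun relactonisation and leaves the Weinreb amide untouched; epimerisation next to the aldehyde is of no consequence.

Step 4
Reactants: 6 2-docosyl-N-methoxy-N,3-dimethyl-4-oxobutanamide; 7 vinylmagnesium bromide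
Product: 9 3-docosyl-4-methyl-5-vinyldihydrofuran-2(3H)-one (diastereomer mixture), via allylic alcohol amide 8 (not isolated)
Conditions: CH2=CHMgBr (1.1 equiv), THF, –78 °C; AcOH quench at –78 °C; then CSA (1.1 equiv), CH2Cl2, rt
Reagents that add atoms: none
Why: Chemoselective Grignard addition, the aldehyde being far more electrophilic than the Weinreb amide at –78 °C, followed by acid-promoted lactonisation of the γ-hydroxy amide with loss of MeNHOMe, which stores the carbinol in a lactone that is also the acyl donor for step 5; the new carbinol centre forms without control and is oxidised away in step 6.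

Step 5
Reactants: 9 3-docosyl-4-methyl-5-vinyldihydrofuran-2(3H)-one; 10 methyl vinyl ether
Product: 13 4-docosyl-6-hydroxy-2-methoxy-5-methylocta-1,7-dien-3-one (diastereomer mixture), via 1-methoxyvinyllithium 11 (not isolated), via cyclic hemiketal 12 (not isolated)
Conditions: 10 (excess), t-BuLi, THF, –78 → 0 °C; then 9, –78 °C; H2O quench at –78 °C
Reagents that add atoms: none
Why: Addition of an acyl anion equivalent to a lactone, in which α-lithiated methyl vinyl ether adds once to the only electrophile present because the lithium hemiketalate does not collapse to a ketone before the quench; the product is the open-chain hydroxy ketone in ring–chain equilibrium with hemiketal 12.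

Step 6
Reactants: 13 4-docosyl-6-hydroxy-2-methoxy-5-methylocta-1,7-dien-3-one (equilibrium mixture with 12)
Product: 14 4-docosyl-2-methoxy-5-methylocta-1,7-diene-3,6-dione (diastereomer mixture)
Conditions: Dess–Martin periodinane, NaHCO3, CH2Cl2, 0 °C; used at once
Reagents that add atoms: none
Why: Dess–Martin oxidation of the secondary allylic alcohol, in which only the open-chain tautomer is oxidised and its consumption drains the hemiketal through the ring–chain equilibrium, as in the known lactone, lactol, 1,4-diketone sequence; NaHCO3 shields the enol ether from AcOH, and the diketone can no longer form a hemiketal.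

Step 7
Reactants: 14 4-docosyl-2-methoxy-5-methylocta-1,7-diene-3,6-dione
Product: 15 6-docosyl-2-methoxy-5-methylcyclohex-2-ene-1,4-dione (diastereomer mixture)
Conditions: second-generation Grubbs catalyst (H2IMes)(PCy3)Cl2Ru=CHPh (10 mol %), PhMe (0.005 M), 80 °C, Ar sparge
Reagents that add atoms: none
Why: Ring-closing olefin metathesis, in which the ruthenium benzylidene should exchange first with the C7=C8 vinyl ketone terminus of 14 (chain numbering), the only monosubstituted and unhindered olefin, and the alkylidene then sitting on C7 adds across the tethered C1=C2(OMe) olefin with ruthenium on the CH2 carbon; cycloreversion of this ruthenacyclobutane joins chain carbons C7 and C2 as ring carbons C3 and C2 and passes on a methylidene, so that C1 and C8 leave together as ethene. The closest known reaction type is the metathesis benzannulation, in which an acyclic dienone is closed to a cyclohexenone or cyclohexenedione that is the keto tautomer of a phenol or hydroquinone, together with ring closures onto 1,1-disubstituted enol ether and acrylate-type olefins. The six-membered carbocycle is closed by joining the two inner olefinic carbons of a 1,7-diene, a strain-free closure made irreversible by loss of ethene. No stereocentre is formed, and the two existing ones are carried as a mixture that a six-membered ring accommodates in either relative configuration. The selectivity needed is ring closure over cross-metathesis and over capture of ruthenium as a methoxy(acyl)carbene: the enol ether olefin is 1,1-disubstituted and deactivated by its carbonyl, so it should react only when held next to the loaded alkylidene, the two vicinal substituents on the backbone favour the folded conformer, and high dilution with removal of ethene suppresses dimerisation.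

Step 8
Reactants: 15 6-docosyl-2-methoxy-5-methylcyclohex-2-ene-1,4-dione
Product: 17 3-docosyl-5-methoxy-2-methylcyclohexa-2,5-diene-1,4-dione, via hydroquinone 16 (not isolated)
Conditions: Et3N (0.2 equiv), CH2Cl2, rt, Ar; then Ag2O, MgSO4, rt
Reagents that add atoms: none
Why: Amine-catalysed keto–enol tautomerisation turns the ene-dione into its aromatic hydroquinone tautomer, which Ag2O oxidises to the para-quinone (hydroquinone oxidation); both sp3 centres become sp2, so all diastereomers should converge on the single achiral target.

Compound list
1 | 4-methyldihydrofuran-2(3H)-one (β-methyl-γ-butyrolactone, racemic) | CC1COC(=O)C1 | starting material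
2 | 1-bromodocosane | CCCCCCCCCCCCCCCCCCCCCCBr | starting material
3 | lithium 4-methyl-4,5-dihydrofuran-2-olate (lithium enolate of 1, not isolated) | CC1COC(O[Li])=C1 | intermediate
4 | 3-docosyl-4-methyldihydrofuran-2(3H)-one (racemic, trans expected to predominate) | CCCCCCCCCCCCCCCCCCCCCCC1C(C)COC1=O | intermediate
5 | 2-docosyl-4-hydroxy-N-methoxy-N,3-dimethylbutanamide (racemic diastereomer mixture) | CCCCCCCCCCCCCCCCCCCCCCC(C(C)CO)C(=O)N(C)OC | intermediate
6 | 2-docosyl-N-methoxy-N,3-dimethyl-4-oxobutanamide (racemic diastereomer mixture) | CCCCCCCCCCCCCCCCCCCCCCC(C(C)C=O)C(=O)N(C)OC | intermediate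
7 | vinylmagnesium bromide | C=C[Mg]Br | starting material
8 | 2-docosyl-4-hydroxy-N-methoxy-N,3-dimethylhex-5-enamide (diastereomer mixture, not isolated) | CCCCCCCCCCCCCCCCCCCCCCC(C(C)C(O)C=C)C(=O)N(C)OC | intermediate
9 | 3-docosyl-4-methyl-5-vinyldihydrofuran-2(3H)-one (racemic diastereomer mixture) | C=CC1OC(=O)C(CCCCCCCCCCCCCCCCCCCCCC)C1C | intermediate
10 | methyl vinyl ether | C=COC | starting material
11 | 1-methoxyvinyllithium (not isolated) | [Li]C(=C)OC | intermediate
12 | 3-docosyl-2-(1-methoxyvinyl)-4-methyl-5-vinyltetrahydrofuran-2-ol (cyclic hemiketal, ring–chain tautomer of 13, diastereomer mixture, not isolated as such) | C=CC1OC(O)(C(OC)=C)C(CCCCCCCCCCCCCCCCCCCCCC)C1C | intermediate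
13 | 4-docosyl-6-hydroxy-2-methoxy-5-methylocta-1,7-dien-3-one (racemic diastereomer mixture) | C=CC(O)C(C)C(CCCCCCCCCCCCCCCCCCCCCC)C(=O)C(OC)=C | intermediate
14 | 4-docosyl-2-methoxy-5-methylocta-1,7-diene-3,6-dione (racemic diastereomer mixture) | C=CC(=O)C(C)C(CCCCCCCCCCCCCCCCCCCCCC)C(=O)C(OC)=C | intermediate
15 | 6-docosyl-2-methoxy-5-methylcyclohex-2-ene-1,4-dione (racemic diastereomer mixture) | COC1=CC(=O)C(C)C(CCCCCCCCCCCCCCCCCCCCCC)C1=O | intermediate
16 | 3-docosyl-5-methoxy-2-methylbenzene-1,4-diol (achiral, not isolated) | COc1cc(O)c(C)c(CCCCCCCCCCCCCCCCCCCCCC)c1O | intermediate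
17 | 3-docosyl-5-methoxy-2-methylcyclohexa-2,5-diene-1,4-dione (CNP0219396.0, achiral) | CCCCCCCCCCCCCCCCCCCCCCC1=C(C)C(=O)C=C(OC)C1=O | target

Total step count: 8. Longest linear sequence: 8 steps (1 to 17).

Steps most likely to fail

Step 7. Both olefins are conjugated to carbonyl groups, so turnover may be slow. The catalyst may be parked as a methoxy-substituted carbene on the enol ether carbon, and the vinyl ketone may oligomerise by cross-metathesis or polymerise before the ring closes. The fallback runs the same ring closure at the diol oxidation level, where neither olefin is carbonyl-conjugated, and sets out from lactone 9. Reduction with i-Bu2AlH (PhMe, –78 °C) should give the lactol 3-docosyl-4-methyl-5-vinyltetrahydrofuran-2-ol F1. An excess of 1-methoxyvinyllithium 11 (THF, –78 → 0 °C) should open it to 4-docosyl-2-methoxy-5-methylocta-1,7-diene-3,6-diol F2. Ring-closing metathesis of this allylic alcohol and enol ether diene with second-generation Grubbs catalyst (H2IMes)(PCy3)Cl2Ru=CHPh (CH2Cl2, 40 °C, high dilution) should give 6-docosyl-2-methoxy-5-methylcyclohex-2-ene-1,4-diol F3. Dess–Martin oxidation of both carbinols (NaHCO3, CH2Cl2) comes back to the route at 15.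

Step 5. The lactone may take up the lithium reagent twice or be deprotonated at C3 instead of attacked, or the enol ether adduct may be lost on work-up. The fallback changes the acyl donor to a Weinreb amide, whose chelated adduct releases the ketone only on quench, and sets out from aldehyde 6. Vinylmagnesium bromide 7 is added as in step 4, the mixture is quenched cold, and crude 8 is silylated at once (TESOTf, 2,6-lutidine, CH2Cl2, –78 °C) before it lactonises, which should give 2-docosyl-N-methoxy-N,3-dimethyl-4-(triethylsilyloxy)hex-5-enamide F4. Reagent 11 (THF, –78 °C) should convert it into 4-docosyl-2-methoxy-5-methyl-6-(triethylsilyloxy)octa-1,7-dien-3-one F5. Desilylation with TBAF buffered by AcOH (THF, 0 °C) comes back to the route at 13.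

Step 1. The waxy bromide dissolves poorly at low temperature, so substitution may be slow, and on warming the enolate may condense with unreacted lactone or be alkylated twice. The fallback replaces the SN2 step by an aldol condensation and hydrogenation and sets out from lactone 1. Its enolate 3 is added to docosanal (THF, –78 °C), which should give 3-(1-hydroxydocosyl)-4-methyldihydrofuran-2(3H)-one F6. Mesylation (MsCl, Et3N, CH2Cl2, 0 °C) should give 1-(4-methyl-2-oxotetrahydrofuran-3-yl)docosyl methanesulfonate F7, and elimination with DBU should give 3-docosylidene-4-methyldihydrofuran-2(3H)-one F8. Hydrogenation (H2, Pd/C, EtOAc) comes back to the route at 4.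

Further compounds
F1 | step 7 | 3-docosyl-4-methyl-5-vinyltetrahydrofuran-2-ol | C=CC1OC(O)C(CCCCCCCCCCCCCCCCCCCCCC)C1C
F2 | step 7 | 4-docosyl-2-methoxy-5-methylocta-1,7-diene-3,6-diol | C=CC(O)C(C)C(CCCCCCCCCCCCCCCCCCCCCC)C(O)C(OC)=C
F3 | step 7 | 6-docosyl-2-methoxy-5-methylcyclohex-2-ene-1,4-diol | COC1=CC(O)C(C)C(CCCCCCCCCCCCCCCCCCCCCC)C1O
F4 | step 5 | 2-docosyl-N-methoxy-N,3-dimethyl-4-(triethylsilyloxy)hex-5-enamide | CCCCCCCCCCCCCCCCCCCCCCC(C(C)C(O[Si](CC)(CC)CC)C=C)C(=O)N(C)OC
F5 | step 5 | 4-docosyl-2-methoxy-5-methyl-6-(triethylsilyloxy)octa-1,7-dien-3-one | C=CC(O[Si](CC)(CC)CC)C(C)C(CCCCCCCCCCCCCCCCCCCCCC)C(=O)C(OC)=C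
F6 | step 1 | 3-(1-hydroxydocosyl)-4-methyldihydrofuran-2(3H)-one | CCCCCCCCCCCCCCCCCCCCCC(O)C1C(C)COC1=O
F7 | step 1 | 1-(4-methyl-2-oxotetrahydrofuran-3-yl)docosyl methanesulfonate | CCCCCCCCCCCCCCCCCCCCCC(OS(C)(=O)=O)C1C(C)COC1=O
F8 | step 1 | 3-docosylidene-4-methyldihydrofuran-2(3H)-one | CCCCCCCCCCCCCCCCCCCCCC=C1C(C)COC1=O
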